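**Retrosynthetic overview**
1. Target ⇐ (Z)-1,5-diol from a temporary eight-membered silaketal ring (silicon-tethered RCM fixes the Z side-chain alkene) ⇐ C1′ aldehyde by reagent-controlled allylboration.
2. Nine-membered ring ⇐ anionic oxy-Cope ring expansion of a 2-vinyl-3-isopropenylbicyclo[3.2.0]heptan-2-ol; the C8 ketone becomes the exocyclic methylene and C5 is oxidised allylically.
3. Cyclobutane and cyclopentane ⇐ one CuOTf-catalysed intramolecular [2+2] photocycloaddition of an acyclic divinyl carbinol (key step), steered by the C3 stereocentre, which the ring expansion later erases.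
4. Divinyl carbinol ⇐ Evans alkylation of a senecioyl imide dienolate with an (E)-allylic chloride made from prenyl chloride.
5. Ring order: cyclobutane and five-membered ring together, then five → nine, last the temporary silaketal ring (opened again).

Atom labels (C1–C11 ring atoms, C1′–C5′ side chain) are the positions the atoms take in the target, bicyclo[7.2.0]undecane numbering.
Assumption: the (4S) centre, α to the ring ketone, is the thermodynamically preferred C4 epimer and is set by equilibration (step 14).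

Step 1
Reactants: 1 1-chloro-3-methylbut-2-ene (prenyl chloride)
Product: 2 (2E)-4-chloro-2-methylbut-2-en-1-ol
Conditions: SeO2 (cat.), t-BuOOH, CH2Cl2, rt
Reagents that add atoms: tert-butyl hydroperoxide, CC(C)(C)OO
Why: SeO2-catalysed allylic oxidation (ene reaction then [2,3]-shift) hydroxylates the methyl trans to the CH2Cl branch, fixing the (E) geometry that later puts the C11 methyl cis to C2.

Step 2
Reactants: 2 (2E)-4-chloro-2-methylbut-2-en-1-ol
Product: 3 {[(2E)-4-chloro-2-methylbut-2-en-1-yl]oxy}triethylsilane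
Conditions: Et3SiCl, imidazole, CH2Cl2, 0 °C
Reagents that add atoms: chlorotriethylsilane, CC[Si](Cl)(CC)CC
Why: Routine silylation masks the alcohol so that the allylic chloride can serve as an enolate electrophile.

Step 3
Reactants: 4 (4R)-4-benzyl-1,3-oxazolidin-2-one; 5 3-methylbut-2-enoyl chloride
Product: 6 (4R)-4-benzyl-3-(3-methylbut-2-enoyl)-1,3-oxazolidin-2-one
Conditions: n-BuLi, THF, −78 °C; then 5, −78 → 0 °C
Reagents that add atoms: none
Why: N-acylation of the lithiated Evans oxazolidinone installs the auxiliary that will control C3.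

Step 4
Reactants: 6 (4R)-4-benzyl-3-(3-methylbut-2-enoyl)-1,3-oxazolidin-2-one; 3 {[(2E)-4-chloro-2-methylbut-2-en-1-yl]oxy}triethylsilane
Product: 8 (4R)-4-benzyl-3-[(2R,4E)-5-methyl-2-(prop-1-en-2-yl)-6-(triethylsilyloxy)hex-4-enoyl]-1,3-oxazolidin-2-one, via sodium dienolate 7 (not isolated)
Conditions: NaN(SiMe3)2, THF, −78 °C; then 3, NaI (cat.), −78 → −30 °C
Reagents that add atoms: none
Why: Evans asymmetric alkylation of the chelated (Z)-dienolate takes place at the α-carbon on the face opposite the benzyl group, giving the deconjugated (R) centre (C3) that will steer the photocycloaddition.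

Step 5
Reactants: 8 (4R)-4-benzyl-3-[(2R,4E)-5-methyl-2-(prop-1-en-2-yl)-6-(triethylsilyloxy)hex-4-enoyl]-1,3-oxazolidin-2-one
Product: 9 methyl (2R,4E)-5-methyl-2-(prop-1-en-2-yl)-6-(triethylsilyloxy)hex-4-enoate
Conditions: MeMgBr, MeOH, CH2Cl2, 0 °C
Reagents that add atoms: bromo(methoxy)magnesium (from MeMgBr and MeOH), CO[Mg]Br
Why: Mild magnesium methoxide transesterification removes and returns the auxiliary without epimerising or conjugating the β,γ-unsaturated α-centre.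

Step 6
Reactants: 9 methyl (2R,4E)-5-methyl-2-(prop-1-en-2-yl)-6-(triethylsilyloxy)hex-4-enoate
Product: 10 (4R,6E)-3-ethenyl-7-methyl-4-(prop-1-en-2-yl)-8-(triethylsilyloxy)octa-1,6-dien-3-ol
Conditions: CH2=CHMgBr (3.5 equiv), LaCl3·2LiCl (cat.), THF, 0 °C
Reagents that add atoms: vinylmagnesium bromide, C=C[Mg]Br
Why: Double Grignard addition to the ester, lanthanum-promoted to suppress enolisation, gives the tertiary divinyl carbinol whose vinyl groups supply C9/C10 and C6/C7.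

Step 7
Reactants: 10 (4R,6E)-3-ethenyl-7-methyl-4-(prop-1-en-2-yl)-8-(triethylsilyloxy)octa-1,6-dien-3-ol
Product: 11 (1S,2S,3R,5S,6S)-2-ethenyl-6-methyl-3-(prop-1-en-2-yl)-6-[(triethylsilyloxy)methyl]bicyclo[3.2.0]heptan-2-ol
Conditions: (CuOTf)2·C6H6 (5 mol%), hν (254 nm, quartz), Et2O, rt
Reagents that add atoms: none
Why: The Salomon–Kochi CuOTf-catalysed intramolecular [2+2] photocycloaddition of the 1,6-diene closes the cyclobutane and the cyclopentane in one operation, cis-fused, with the C3 isopropenyl group exo (which relays the absolute configuration to C1 and C9), the hydroxyl endo through copper coordination, and the larger CH2OSiEt3 group exo at C11 so that the C11 methyl is cis to C2.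

Step 8
Reactants: 11 (1S,2S,3R,5S,6S)-2-ethenyl-6-methyl-3-(prop-1-en-2-yl)-6-[(triethylsilyloxy)methyl]bicyclo[3.2.0]heptan-2-ol
Product: 14 (1S,3Z,9R,11S)-4,11-dimethyl-11-[(triethylsilyloxy)methyl]bicyclo[7.2.0]undec-3-en-8-one, via potassium enolate 12 (not isolated), via cis-fused ketone 13 (not isolated)
Conditions: KH, 18-crown-6, THF, 0 °C → rt; then t-BuOH, rt
Reagents that add atoms: none
Why: Anionic oxy-Cope rearrangement of the cis-1,2-dialkenyl cyclopentanolate through a boat transition state expands the five-membered ring by four carbons to the (Z)-cyclononenone (erasing C3 and C8 as stereocentres), and the KOt-Bu formed on quenching epimerises C9, α to the ketone, to the more stable trans ring fusion.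

Step 9
Reactants: 14 (1S,3Z,9R,11S)-4,11-dimethyl-11-[(triethylsilyloxy)methyl]bicyclo[7.2.0]undec-3-en-8-one
Product: 15 (1S,3Z,5RS,9R,11S)-5-hydroxy-4,11-dimethyl-11-[(triethylsilyloxy)methyl]bicyclo[7.2.0]undec-3-en-8-one
Conditions: SeO2 (cat.), t-BuOOH, CH2Cl2, rt
Reagents that add atoms: tert-butyl hydroperoxide, CC(C)(C)OO
Why: SeO2 allylic hydroxylation of a 1-methylcycloalkene attacks the ring CH2 on the more substituted alkene carbon (C5, Guillemonat rules), and the C5 configuration is irrelevant because it becomes the ketone.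

Step 10
Reactants: 15 (1S,3Z,5RS,9R,11S)-5-hydroxy-4,11-dimethyl-11-[(triethylsilyloxy)methyl]bicyclo[7.2.0]undec-3-en-8-one
Product: 16 (1S,3Z,5RS,9R,11S)-11-(hydroxymethyl)-4,11-dimethyl-8-methylidenebicyclo[7.2.0]undec-3-en-5-ol
Conditions: Ph3PCH3Br, KOt-Bu (excess), THF, 0 °C → rt; then 1 M HCl, THF–MeOH, 0 °C
Reagents that add atoms: methylidenetriphenylphosphorane, C=P(c1ccccc1)(c1ccccc1)c1ccccc1
Why: Wittig methylenation of the only ketone (C8) installs the exocyclic methylene, and the acidic work-up removes the triethylsilyl group.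

Step 11
Reactants: 16 (1S,3Z,5RS,9R,11S)-11-(hydroxymethyl)-4,11-dimethyl-8-methylidenebicyclo[7.2.0]undec-3-en-5-ol
Product: 17 (1S,3Z,9R,11S)-4,11-dimethyl-8-methylidene-5-oxobicyclo[7.2.0]undec-3-ene-11-carbaldehyde
Conditions: (COCl)2, DMSO, CH2Cl2, −78 °C; Et3N, −78 → 0 °C
Reagents that add atoms: none
Why: Swern oxidation converts the allylic alcohol into the enone and the neopentyl alcohol into a non-epimerisable aldehyde in one pot.

Step 12
Reactants: 17 (1S,3Z,9R,11S)-4,11-dimethyl-8-methylidene-5-oxobicyclo[7.2.0]undec-3-ene-11-carbaldehyde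
Product: 18 (1S,3Z,9R,11S)-11-[(1S)-1-hydroxybut-3-en-1-yl]-4,11-dimethyl-8-methylidenebicyclo[7.2.0]undec-3-en-5-one
Conditions: (−)-Ipc2B(allyl), Et2O, −78 °C; HOCH2CH2NH2 work-up
Reagents that add atoms: (−)-B-allyldiisopinocampheylborane, C=CCB([C@@H]1C[C@@H]2C[C@H]([C@H]1C)C2(C)C)[C@@H]1C[C@@H]2C[C@H]([C@H]1C)C2(C)C
Why: Brown allylboration through a chair transition state delivers allyl to the Si face of the aldehyde under reagent control, setting C1′ as (S), and the aldehyde reacts far faster than the enone at −78 °C.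

Step 13
Reactants: 18 (1S,3Z,9R,11S)-11-[(1S)-1-hydroxybut-3-en-1-yl]-4,11-dimethyl-8-methylidenebicyclo[7.2.0]undec-3-en-5-one
Product: 20 (1S,3Z,9R,11S)-4,11-dimethyl-8-methylidene-11-[(1S)-1-({[(2-methylprop-2-en-1-yl)oxy]di(propan-2-yl)silyl}oxy)but-3-en-1-yl]bicyclo[7.2.0]undec-3-en-5-one, via chlorosilyl ether 19 (not isolated)
Conditions: i-Pr2SiCl2, imidazole, CH2Cl2, 0 °C; then CH2=C(CH3)CH2OH, rt
Reagents that add atoms: dichlorodi(propan-2-yl)silane, CC(C)[Si](Cl)(Cl)C(C)C; 2-methylprop-2-en-1-ol, C=C(C)CO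
Why: Stepwise silylation links the hindered secondary alcohol and methallyl alcohol through a temporary silicon tether and removes the free hydroxyl before the enone meets base.

Step 14
Reactants: 20 (1S,3Z,9R,11S)-4,11-dimethyl-8-methylidene-11-[(1S)-1-({[(2-methylprop-2-en-1-yl)oxy]di(propan-2-yl)silyl}oxy)but-3-en-1-yl]bicyclo[7.2.0]undec-3-en-5-one
Product: 21 (1S,4S,9R,11S)-4,11-dimethyl-8-methylidene-11-[(1S)-1-({[(2-methylprop-2-en-1-yl)oxy]di(propan-2-yl)silyl}oxy)but-3-en-1-yl]bicyclo[7.2.0]undecan-5-one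
Conditions: [(Ph3P)CuH]6, C6H6–H2O, rt; then DBU (cat.), toluene, 60 °C
Reagents that add atoms: none
Why: Conjugate reduction with Stryker's reagent delivers hydride to C3 of the enone only (the isolated alkenes are inert), and DBU equilibration leaves the C4 methyl in the thermodynamically preferred (4S) configuration.

Step 15
Reactants: 21 (1S,4S,9R,11S)-4,11-dimethyl-8-methylidene-11-[(1S)-1-({[(2-methylprop-2-en-1-yl)oxy]di(propan-2-yl)silyl}oxy)but-3-en-1-yl]bicyclo[7.2.0]undecan-5-one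
Product: 22 (1S,4S,9R,11S)-4,11-dimethyl-8-methylidene-11-[(4S,6Z)-7-methyl-2,2-di(propan-2-yl)-1,3-dioxa-2-silacyclooct-6-en-4-yl]bicyclo[7.2.0]undecan-5-one
Conditions: second-generation Grubbs catalyst, RuCl2(=CHPh)(PCy3)(H2IMes) (5 mol%), toluene (2 mM), 80 °C
Reagents that add atoms: none
Why: Silicon-tethered ring-closing metathesis forms the eight-membered silaketal, which can only hold a cis ring alkene and therefore gives the (Z)-trisubstituted C3′=C4′ bond.

Step 16
Reactants: 22 (1S,4S,9R,11S)-4,11-dimethyl-8-methylidene-11-[(4S,6Z)-7-methyl-2,2-di(propan-2-yl)-1,3-dioxa-2-silacyclooct-6-en-4-yl]bicyclo[7.2.0]undecan-5-one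
Product: 23 (1S,4S,9R,11S)-11-[(1S,3Z)-1,5-dihydroxy-4-methylpent-3-en-1-yl]-4,11-dimethyl-8-methylidenebicyclo[7.2.0]undecan-5-one
Conditions: Bu4NF, THF, 0 °C → rt
Reagents that add atoms: none
Why: Fluoride cleaves both Si–O bonds and releases the (Z)-1,5-diol without touching ketone or alkenes.

Step 17
Reactants: 23 (1S,4S,9R,11S)-11-[(1S,3Z)-1,5-dihydroxy-4-methylpent-3-en-1-yl]-4,11-dimethyl-8-methylidenebicyclo[7.2.0]undecan-5-one
Product: 24 (2Z,5S)-5-acetoxy-5-[(1S,4S,9R,11S)-4,11-dimethyl-8-methylidene-5-oxobicyclo[7.2.0]undecan-11-yl]-2-methylpent-2-en-1-yl acetate (CNP0244219.2)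
Conditions: Ac2O, pyridine, DMAP (cat.), CH2Cl2, rt
Reagents that add atoms: acetic anhydride, CC(=O)OC(C)=O
Why: Standard acetylation of the primary allylic and the secondary alcohol gives the target.

**Compound list**
1 | 1-chloro-3-methylbut-2-ene | CC(C)=CCCl | starting material
2 | (2E)-4-chloro-2-methylbut-2-en-1-ol | OC/C(C)=C/CCl | intermediate
3 | {[(2E)-4-chloro-2-methylbut-2-en-1-yl]oxy}triethylsilane | CC[Si](CC)(CC)OC/C(C)=C/CCl | intermediate
4 | (4R)-4-benzyl-1,3-oxazolidin-2-one | O=C1N[C@H](Cc2ccccc2)CO1 | starting material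
5 | 3-methylbut-2-enoyl chloride | CC(C)=CC(Cl)=O | starting material
6 | (4R)-4-benzyl-3-(3-methylbut-2-enoyl)-1,3-oxazolidin-2-one | CC(C)=CC(=O)N1[C@H](Cc2ccccc2)COC1=O | intermediate
7 | sodium (Z)-dienolate of 6 (not isolated) | [Na+].[O-]/C(=C\C(C)=C)N1[C@H](Cc2ccccc2)COC1=O | intermediate
8 | (4R)-4-benzyl-3-[(2R,4E)-5-methyl-2-(prop-1-en-2-yl)-6-(triethylsilyloxy)hex-4-enoyl]-1,3-oxazolidin-2-one | CC[Si](CC)(CC)OC/C(C)=C/C[C@H](C(C)=C)C(=O)N1[C@H](Cc2ccccc2)COC1=O | intermediate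
9 | methyl (2R,4E)-5-methyl-2-(prop-1-en-2-yl)-6-(triethylsilyloxy)hex-4-enoate | CC[Si](CC)(CC)OC/C(C)=C/C[C@H](C(C)=C)C(=O)OC | intermediate
10 | (4R,6E)-3-ethenyl-7-methyl-4-(prop-1-en-2-yl)-8-(triethylsilyloxy)octa-1,6-dien-3-ol | CC[Si](CC)(CC)OC/C(C)=C/C[C@H](C(C)=C)C(O)(C=C)C=C | intermediate
11 | (1S,2S,3R,5S,6S)-2-ethenyl-6-methyl-3-(prop-1-en-2-yl)-6-[(triethylsilyloxy)methyl]bicyclo[3.2.0]heptan-2-ol | C=C[C@@]1(O)[C@@H](C(C)=C)C[C@H]2[C@@H]1C[C@]2(C)CO[Si](CC)(CC)CC | intermediate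
12 | potassium enolate of 13 (not isolated) | [K+].[O-]C1=CCC/C(C)=C\C[C@H]2[C@@H]1C[C@]2(C)CO[Si](CC)(CC)CC | intermediate
13 | (1S,3Z,9S,11S)-4,11-dimethyl-11-[(triethylsilyloxy)methyl]bicyclo[7.2.0]undec-3-en-8-one, cis-fused (not isolated) | O=C1CCC/C(C)=C\C[C@H]2[C@@H]1C[C@]2(C)CO[Si](CC)(CC)CC | intermediate
14 | (1S,3Z,9R,11S)-4,11-dimethyl-11-[(triethylsilyloxy)methyl]bicyclo[7.2.0]undec-3-en-8-one, trans-fused | O=C1CCC/C(C)=C\C[C@H]2[C@H]1C[C@]2(C)CO[Si](CC)(CC)CC | intermediate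
15 | (1S,3Z,5RS,9R,11S)-5-hydroxy-4,11-dimethyl-11-[(triethylsilyloxy)methyl]bicyclo[7.2.0]undec-3-en-8-one (C5 epimers) | O=C1CCC(O)/C(C)=C\C[C@H]2[C@H]1C[C@]2(C)CO[Si](CC)(CC)CC | intermediate
16 | (1S,3Z,5RS,9R,11S)-11-(hydroxymethyl)-4,11-dimethyl-8-methylidenebicyclo[7.2.0]undec-3-en-5-ol (C5 epimers) | C=C1CCC(O)/C(C)=C\C[C@H]2[C@H]1C[C@]2(C)CO | intermediate
17 | (1S,3Z,9R,11S)-4,11-dimethyl-8-methylidene-5-oxobicyclo[7.2.0]undec-3-ene-11-carbaldehyde | C=C1CCC(=O)/C(C)=C\C[C@H]2[C@H]1C[C@]2(C)C=O | intermediate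
18 | (1S,3Z,9R,11S)-11-[(1S)-1-hydroxybut-3-en-1-yl]-4,11-dimethyl-8-methylidenebicyclo[7.2.0]undec-3-en-5-one | C=C1CCC(=O)/C(C)=C\C[C@H]2[C@H]1C[C@]2(C)[C@H](CC=C)O | intermediate
19 | chlorodi(propan-2-yl)silyl ether of 18 (not isolated) | C=C1CCC(=O)/C(C)=C\C[C@H]2[C@H]1C[C@]2(C)[C@H](CC=C)O[Si](Cl)(C(C)C)C(C)C | intermediate
20 | mixed di(propan-2-yl)silylene bis-ether of 18 and 2-methylprop-2-en-1-ol | C=C1CCC(=O)/C(C)=C\C[C@H]2[C@H]1C[C@]2(C)[C@H](CC=C)O[Si](C(C)C)(C(C)C)OCC(C)=C | intermediate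
21 | (1S,4S,9R,11S)-4,11-dimethyl-8-methylidene-11-[(1S)-1-({[(2-methylprop-2-en-1-yl)oxy]di(propan-2-yl)silyl}oxy)but-3-en-1-yl]bicyclo[7.2.0]undecan-5-one | C=C1CCC(=O)[C@@H](C)CC[C@H]2[C@H]1C[C@]2(C)[C@H](CC=C)O[Si](C(C)C)(C(C)C)OCC(C)=C | intermediate
22 | (1S,4S,9R,11S)-4,11-dimethyl-8-methylidene-11-[(4S,6Z)-7-methyl-2,2-di(propan-2-yl)-1,3-dioxa-2-silacyclooct-6-en-4-yl]bicyclo[7.2.0]undecan-5-one | C=C1CCC(=O)[C@@H](C)CC[C@H]2[C@H]1C[C@]2(C)[C@@H]3C/C=C(/C)CO[Si](C(C)C)(C(C)C)O3 | intermediate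
23 | (1S,4S,9R,11S)-11-[(1S,3Z)-1,5-dihydroxy-4-methylpent-3-en-1-yl]-4,11-dimethyl-8-methylidenebicyclo[7.2.0]undecan-5-one | C=C1CCC(=O)[C@@H](C)CC[C@H]2[C@H]1C[C@]2(C)[C@H](C/C=C(/C)CO)O | intermediate
24 | (2Z,5S)-5-acetoxy-5-[(1S,4S,9R,11S)-4,11-dimethyl-8-methylidene-5-oxobicyclo[7.2.0]undecan-11-yl]-2-methylpent-2-en-1-yl acetate | C=C1CCC(=O)[C@@H](C)CC[C@H]2[C@H]1C[C@]2(C)[C@H](C/C=C(/C)COC(C)=O)OC(C)=O | target

**Totals:** 17 steps; longest linear sequence 16 steps (steps 1, 2, 4–17).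

**Steps most likely to fail**

Step 7 (photocycloaddition). The trisubstituted alkene may react slowly under CuOTf catalysis, the isopropenyl and second vinyl group may interfere, and the stereochemical relay from C3 or the endo preference of the hydroxyl may be incomplete. Fallback: leave the route at 9. DIBAL-H at −78 °C gives (2R,4E)-5-methyl-2-(prop-1-en-2-yl)-6-(triethylsilyloxy)hex-4-enal F1. Vinylmagnesium bromide gives the secondary dienol (4R,6E)-7-methyl-4-(prop-1-en-2-yl)-8-(triethylsilyloxy)octa-1,6-dien-3-ol F2. Dess–Martin oxidation gives the vinyl ketone (4R,6E)-7-methyl-4-(prop-1-en-2-yl)-8-(triethylsilyloxy)octa-1,6-dien-3-one F3. Its intramolecular enone–alkene [2+2] photocycloaddition (350 nm, rule of five) gives (1S,3R,5S,6S)-6-methyl-3-(prop-1-en-2-yl)-6-[(triethylsilyloxy)methyl]bicyclo[3.2.0]heptan-2-one F4, in which the isopropenyl group can equilibrate to exo. Vinylmagnesium bromide with LaCl3·2LiCl then adds from the convex face and rejoins the route at 11.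

Step 9 (allylic hydroxylation). SeO2 may attack the C4 methyl, C2 or the ketone α-position instead of C5. Fallback: leave at 14. CrO3·3,5-dimethylpyrazole oxidises C5 directly to (1S,3Z,9R,11S)-4,11-dimethyl-11-[(triethylsilyloxy)methyl]bicyclo[7.2.0]undec-3-ene-5,8-dione F5. One equivalent of Ph3P=CH2 methylenates only the non-conjugated C8 ketone to give (1S,3Z,9R,11S)-4,11-dimethyl-8-methylidene-11-[(triethylsilyloxy)methyl]bicyclo[7.2.0]undec-3-en-5-one F6. Swern oxidation, which converts a primary triethylsilyl ether directly into the aldehyde, rejoins the route at 17.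

Step 14 (C4 configuration). Equilibration may favour the (4R) epimer or give a mixture. Fallback: leave at 20. RhCl(PPh3)3-catalysed 1,4-hydrosilylation with Et3SiH gives the triethylsilyl enol ether of 21 F7. Kinetic, reagent-controlled protonation with the chiral Brønsted acid BINOL·SnCl4 (the enantiomer that protonates the required face of C4) then gives 21 without relying on thermodynamic preference.

**Further compounds**
F1 | step 7 | (2R,4E)-5-methyl-2-(prop-1-en-2-yl)-6-(triethylsilyloxy)hex-4-enal | CC[Si](CC)(CC)OC/C(C)=C/C[C@H](C(C)=C)C=O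
F2 | step 7 | (4R,6E)-7-methyl-4-(prop-1-en-2-yl)-8-(triethylsilyloxy)octa-1,6-dien-3-ol (C3 epimers) | CC[Si](CC)(CC)OC/C(C)=C/C[C@H](C(C)=C)C(O)C=C
F3 | step 7 | (4R,6E)-7-methyl-4-(prop-1-en-2-yl)-8-(triethylsilyloxy)octa-1,6-dien-3-one | CC[Si](CC)(CC)OC/C(C)=C/C[C@H](C(C)=C)C(=O)C=C
F4 | step 7 | (1S,3R,5S,6S)-6-methyl-3-(prop-1-en-2-yl)-6-[(triethylsilyloxy)methyl]bicyclo[3.2.0]heptan-2-one | O=C1[C@@H](C(C)=C)C[C@H]2[C@@H]1C[C@]2(C)CO[Si](CC)(CC)CC
F5 | step 9 | (1S,3Z,9R,11S)-4,11-dimethyl-11-[(triethylsilyloxy)methyl]bicyclo[7.2.0]undec-3-ene-5,8-dione | O=C1CCC(=O)/C(C)=C\C[C@H]2[C@H]1C[C@]2(C)CO[Si](CC)(CC)CC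
F6 | step 9 | (1S,3Z,9R,11S)-4,11-dimethyl-8-methylidene-11-[(triethylsilyloxy)methyl]bicyclo[7.2.0]undec-3-en-5-one | C=C1CCC(=O)/C(C)=C\C[C@H]2[C@H]1C[C@]2(C)CO[Si](CC)(CC)CC
F7 | step 14 | triethylsilyl enol ether of 21 | C=C1CCC(O[Si](CC)(CC)CC)=C(C)CC[C@H]2[C@H]1C[C@]2(C)[C@H](CC=C)O[Si](C(C)C)(C(C)C)OCC(C)=C
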